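Ring A (4-hydroxy-2-methoxyphenyl) is the only ring with a methyl ether, so it is not carried through the synthesis but assembled from acyclic pieces. The disconnection cuts its C1–C2 and C5–C6 bonds: an enantiopure terminal ynone, whose carbonyl carbon becomes the CH2 on C1 of ring A, undergoes Diels–Alder reaction with 1,1-dimethoxy-3-(trimethylsilyloxy)buta-1,3-diene, and loss of methanol delivers the arene with OMe at C2 and free OH at C4 in one operation. The ynone already holds the (R)-diarylmethine centre with benzyl-protected rings B and C and a bromine at C5 of ring C, the handle for the ring D ketone chain.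

Key step: step 7

Assumption: the stereocentre is read from the SMILES as (R) (priorities ring C > ring B > CH2 > H); this descriptor holds for every intermediate from 5 onward.
Remark: ring D is joined through the stable allylic alcohol 18, because Heck arylation of a secondary allylic alcohol gives the saturated aryl ketone directly and no polymerisable aryl vinyl ketone is needed.

Step 1
Reactants: 1 5-bromo-2,4-dihydroxybenzaldehyde
Product: 2 2,4-bis(benzyloxy)-5-bromobenzaldehyde
Conditions: BnBr (2.3 equiv), K2CO3, DMF, 60 °C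
Reagents that add atoms: benzyl bromide, BrCc1ccccc1
Why: Williamson ether synthesis, in which both phenoxides (including the hydrogen-bonded 2-OH at this temperature) displace bromide while the aldehyde and aryl bromide stay inert.

Step 2
Reactants: 2 2,4-bis(benzyloxy)-5-bromobenzaldehyde
Product: 3 (2E)-3-[2,4-bis(benzyloxy)-5-bromophenyl]-N-methoxy-N-methylprop-2-enamide
Conditions: Ph3P=CHC(O)N(OMe)Me, toluene, 90 °C
Reagents that add atoms: N-methoxy-N-methyl-2-(triphenyl-λ5-phosphanylidene)acetamide, CON(C)C(=O)C=P(c1ccccc1)(c1ccccc1)c1ccccc1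
Why: Wittig olefination with a stabilised ylide, which should give the (E)-alkene with an aromatic aldehyde.

Step 3
Reactants: 3 (2E)-3-[2,4-bis(benzyloxy)-5-bromophenyl]-N-methoxy-N-methylprop-2-enamide; 4 4-(benzyloxy)phenylboronic acid
Product: 5 (3R)-3-[2,4-bis(benzyloxy)-5-bromophenyl]-3-[4-(benzyloxy)phenyl]-N-methoxy-N-methylpropanamide
Conditions: 4 (2.5 equiv), Rh(acac)(C2H4)2 (3 mol%), (S)-BINAP (3.3 mol%), K2CO3 (0.5 equiv), dioxane–H2O 10:1, 100 °C
Reagents that add atoms: none
Why: Hayashi–Miyaura reaction, in which the aryl group passes from boron to monovalent rhodium, the (E)-enamide inserts into the Rh–aryl bond and water protonates the oxa-π-allyl rhodium species; the C2-symmetric (S)-BINAP ligand differentiates the two faces of C3 and, by the usual model for (E)-configured acyclic acceptors, should give the (R) centre ((R)-BINAP gives the mirror image), while the aryl bromide is inert to this catalyst.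

Step 4
Reactants: 5 (3R)-3-[2,4-bis(benzyloxy)-5-bromophenyl]-3-[4-(benzyloxy)phenyl]-N-methoxy-N-methylpropanamide
Product: 7 (5R)-5-[2,4-bis(benzyloxy)-5-bromophenyl]-5-[4-(benzyloxy)phenyl]pent-1-yn-3-one, via bromomagnesium hemiaminal chelate 6 (not isolated)
Conditions: HC≡CMgBr (3 equiv), THF, 0 °C → rt; inverse quench into 1 M HCl, 0 °C
Reagents that add atoms: ethynylmagnesium bromide, C#C[Mg]Br
Why: Weinreb ketone synthesis, in which the alkynyl Grignard reagent adds once to give the chelated tetrahedral adduct 6 that releases the ynone only on quench, and the cold acidic quench protonates the liberated N,O-dimethylhydroxylamine before it can add to the ynone; the stereocentre is not involved.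

Step 5
Reactants: 8 1,1-dimethoxyethene
Product: 9 4,4-dimethoxybut-3-en-2-one
Conditions: CH3COCl, Et3N, Et2O, 0 °C → rt
Reagents that add atoms: acetyl chloride, CC(=O)Cl
Why: C-acylation of a ketene acetal at its nucleophilic CH2 carbon, followed by deprotonation of the dimethoxycarbenium ion by the amine to give the β,β-dimethoxy enone.

Step 6
Reactants: 9 4,4-dimethoxybut-3-en-2-one
Product: 11 1,1-dimethoxy-3-(trimethylsilyloxy)buta-1,3-diene, via lithium dienolate 10 (not isolated)
Conditions: LiN(i-Pr)2, THF, −78 °C; Me3SiCl, −78 °C → rt; non-aqueous work-up, distillation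
Reagents that add atoms: chlorotrimethylsilane, C[Si](C)(C)Cl
Why: Silyl enol ether formation, in which kinetic deprotonation of the only enolisable position (the methyl group) gives the cross-conjugated dienolate 10 and silicon is then delivered to oxygen.

Step 7
Reactants: 7 (5R)-5-[2,4-bis(benzyloxy)-5-bromophenyl]-5-[4-(benzyloxy)phenyl]pent-1-yn-3-one; 11 1,1-dimethoxy-3-(trimethylsilyloxy)buta-1,3-diene
Product: 14 (3R)-3-[2,4-bis(benzyloxy)-5-bromophenyl]-3-[4-(benzyloxy)phenyl]-1-(4-hydroxy-2-methoxyphenyl)propan-1-one, via dimethoxycyclohexadiene cycloadduct 12 (not isolated), via aryl trimethylsilyl ether 13 (not isolated)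
Conditions: 11 (2.5 equiv), toluene, rt → 60 °C; then 1 M HCl, THF, rt
Reagents that add atoms: none
Why: The diene 11, whose three oxygen donors raise the HOMO and place its largest coefficient on the CH2 terminus, and the ynone 7, whose LUMO is largest on the terminal alkyne carbon, should combine in a normal-demand, strongly asynchronous Diels–Alder reaction in which the diene CH2 bonds to the ynone β-carbon and the acetal carbon to the α-carbon, giving cyclohexa-1,4-diene 12. The closest known reaction type is the cycloaddition of 1,1-dimethoxy-3-silyloxybutadienes with acetylenic ketones and esters followed by aromatisation. Ring A closes by intermolecular [4+2] cycloaddition, which forms both new C–C bonds of the six-membered ring; acid then drives 1,4-elimination of methanol from 12 to the aryl silyl ether 13 and cleaves the O–Si bond to give phenol 14. No stereocentre is created, and the existing (R) centre is β to the carbonyl, carries no acidic hydrogen and is not touched. The step needs regioselectivity, which the matched polarity of the two partners secures (OMe ortho and OH para to the acyl group), and chemoselectivity, which holds because the aryl bromide, the benzyl ethers and the saturated chain are inert to a neutral thermal cycloaddition and to dilute acid.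

Step 8
Reactants: 14 (3R)-3-[2,4-bis(benzyloxy)-5-bromophenyl]-3-[4-(benzyloxy)phenyl]-1-(4-hydroxy-2-methoxyphenyl)propan-1-one
Product: 16 4-{(3R)-3-[2,4-bis(benzyloxy)-5-bromophenyl]-3-[4-(benzyloxy)phenyl]propyl}-3-methoxyphenol, via benzylic carbinol 15 (not isolated)
Conditions: Et3SiH (4 equiv), CF3CO2H (10 equiv), CH2Cl2, 0 °C → rt
Reagents that add atoms: none
Why: Ionic hydrogenation (silane–acid reduction), in which the protonated electron-rich aryl ketone takes up hydride to give carbinol 15, which ionises to a benzylic cation stabilised by the para-hydroxy and ortho-methoxy groups of ring A and takes up a second hydride; the limited acid charge and low temperature should leave the benzyl ethers, the aryl bromide and the remote stereocentre untouched.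

Step 9
Reactants: 17 4-(benzyloxy)benzaldehyde
Product: 18 1-[4-(benzyloxy)phenyl]prop-2-en-1-ol (racemic)
Conditions: CH2=CHMgBr, THF, −78 → 0 °C; sat. NH4Cl
Reagents that add atoms: vinylmagnesium bromide, C=C[Mg]Br
Why: Grignard 1,2-addition to an aromatic aldehyde; the carbinol centre is left racemic because it becomes the ketone carbon in step 10.

Step 10
Reactants: 16 4-{(3R)-3-[2,4-bis(benzyloxy)-5-bromophenyl]-3-[4-(benzyloxy)phenyl]propyl}-3-methoxyphenol; 18 1-[4-(benzyloxy)phenyl]prop-2-en-1-ol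
Product: 20 3-{2,4-bis(benzyloxy)-5-[(1R)-1-[4-(benzyloxy)phenyl]-3-(4-hydroxy-2-methoxyphenyl)propyl]phenyl}-1-[4-(benzyloxy)phenyl]propan-1-one, via enol 19 (not isolated)
Conditions: 18 (2 equiv), Pd(OAc)2 (5 mol%), P(o-tol)3 (10 mol%), n-Bu4NBr, NaHCO3, DMF, 100 °C
Reagents that add atoms: none
Why: Heck reaction of an aryl bromide with a secondary allylic alcohol, in which the arylpalladium species adds to the terminal alkene carbon and β-hydride elimination toward the carbinol C–H gives enol 19, which tautomerises to the saturated aryl ketone; the weak base leaves the ring A phenol and the stereocentre untouched.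

Step 11
Reactants: 20 3-{2,4-bis(benzyloxy)-5-[(1R)-1-[4-(benzyloxy)phenyl]-3-(4-hydroxy-2-methoxyphenyl)propyl]phenyl}-1-[4-(benzyloxy)phenyl]propan-1-one
Product: 21 3-{2,4-dihydroxy-5-[(1R)-3-(4-hydroxy-2-methoxyphenyl)-1-(4-hydroxyphenyl)propyl]phenyl}-1-(4-hydroxyphenyl)propan-1-one
Conditions: H2 (1 atm), 10% Pd/C, EtOAc–MeOH, rt, stopped after uptake for four benzyl groups
Reagents that add atoms: none
Why: Catalytic hydrogenolysis of the four aryl benzyl ethers, which should be much faster under neutral ambient-pressure conditions than reduction of the electron-rich 4-hydroxyphenyl ketone, while the methyl ether and the C–H stereocentre are not cleaved.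

Compound list
1 | 5-bromo-2,4-dihydroxybenzaldehyde | O=Cc1cc(Br)c(O)cc1O | starting material
2 | 2,4-bis(benzyloxy)-5-bromobenzaldehyde | O=Cc1cc(Br)c(OCc2ccccc2)cc1OCc1ccccc1 | intermediate
3 | (2E)-3-[2,4-bis(benzyloxy)-5-bromophenyl]-N-methoxy-N-methylprop-2-enamide | CON(C)C(=O)/C=C/c1cc(Br)c(OCc2ccccc2)cc1OCc1ccccc1 | intermediate
4 | 4-(benzyloxy)phenylboronic acid | OB(O)c1ccc(OCc2ccccc2)cc1 | starting material
5 | (3R)-3-[2,4-bis(benzyloxy)-5-bromophenyl]-3-[4-(benzyloxy)phenyl]-N-methoxy-N-methylpropanamide | CON(C)C(=O)C[C@H](c1ccc(OCc2ccccc2)cc1)c1cc(Br)c(OCc2ccccc2)cc1OCc1ccccc1 | intermediate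
6 | bromomagnesium alkoxide of the tetrahedral adduct of 5 with the ethynyl group (carbinol carbon unassigned) | C#CC(O[Mg]Br)(N(C)OC)C[C@H](c1ccc(OCc2ccccc2)cc1)c1cc(Br)c(OCc2ccccc2)cc1OCc1ccccc1 | intermediate
7 | (5R)-5-[2,4-bis(benzyloxy)-5-bromophenyl]-5-[4-(benzyloxy)phenyl]pent-1-yn-3-one | C#CC(=O)C[C@H](c1ccc(OCc2ccccc2)cc1)c1cc(Br)c(OCc2ccccc2)cc1OCc1ccccc1 | intermediate
8 | 1,1-dimethoxyethene | C=C(OC)OC | starting material
9 | 4,4-dimethoxybut-3-en-2-one | CC(=O)C=C(OC)OC | intermediate
10 | lithium 4,4-dimethoxybuta-1,3-dien-2-olate | [Li]OC(=C)C=C(OC)OC | intermediate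
11 | 1,1-dimethoxy-3-(trimethylsilyloxy)buta-1,3-diene | COC(OC)=CC(=C)O[Si](C)(C)C | intermediate
12 | (3R)-3-[2,4-bis(benzyloxy)-5-bromophenyl]-3-[4-(benzyloxy)phenyl]-1-[6,6-dimethoxy-4-(trimethylsilyloxy)cyclohexa-1,4-dien-1-yl]propan-1-one | COC1(OC)C=C(O[Si](C)(C)C)CC=C1C(=O)C[C@H](c1ccc(OCc2ccccc2)cc1)c1cc(Br)c(OCc2ccccc2)cc1OCc1ccccc1 | intermediate
13 | (3R)-3-[2,4-bis(benzyloxy)-5-bromophenyl]-3-[4-(benzyloxy)phenyl]-1-[2-methoxy-4-(trimethylsilyloxy)phenyl]propan-1-one | COc1cc(O[Si](C)(C)C)ccc1C(=O)C[C@H](c1ccc(OCc2ccccc2)cc1)c1cc(Br)c(OCc2ccccc2)cc1OCc1ccccc1 | intermediate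
14 | (3R)-3-[2,4-bis(benzyloxy)-5-bromophenyl]-3-[4-(benzyloxy)phenyl]-1-(4-hydroxy-2-methoxyphenyl)propan-1-one | COc1cc(O)ccc1C(=O)C[C@H](c1ccc(OCc2ccccc2)cc1)c1cc(Br)c(OCc2ccccc2)cc1OCc1ccccc1 | intermediate
15 | 4-{(3R)-3-[2,4-bis(benzyloxy)-5-bromophenyl]-3-[4-(benzyloxy)phenyl]-1-hydroxypropyl}-3-methoxyphenol (carbinol carbon unassigned) | COc1cc(O)ccc1C(O)C[C@H](c1ccc(OCc2ccccc2)cc1)c1cc(Br)c(OCc2ccccc2)cc1OCc1ccccc1 | intermediate
16 | 4-{(3R)-3-[2,4-bis(benzyloxy)-5-bromophenyl]-3-[4-(benzyloxy)phenyl]propyl}-3-methoxyphenol | COc1cc(O)ccc1CC[C@H](c1ccc(OCc2ccccc2)cc1)c1cc(Br)c(OCc2ccccc2)cc1OCc1ccccc1 | intermediate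
17 | 4-(benzyloxy)benzaldehyde | O=Cc1ccc(OCc2ccccc2)cc1 | starting material
18 | 1-[4-(benzyloxy)phenyl]prop-2-en-1-ol (racemic) | C=CC(O)c1ccc(OCc2ccccc2)cc1 | intermediate
19 | 4-{(3R)-3-[2,4-bis(benzyloxy)-5-{3-[4-(benzyloxy)phenyl]-3-hydroxyprop-2-en-1-yl}phenyl]-3-[4-(benzyloxy)phenyl]propyl}-3-methoxyphenol (enol) | COc1cc(O)ccc1CC[C@H](c1ccc(OCc2ccccc2)cc1)c1cc(CC=C(O)c2ccc(OCc3ccccc3)cc2)c(OCc2ccccc2)cc1OCc1ccccc1 | intermediate
20 | 3-{2,4-bis(benzyloxy)-5-[(1R)-1-[4-(benzyloxy)phenyl]-3-(4-hydroxy-2-methoxyphenyl)propyl]phenyl}-1-[4-(benzyloxy)phenyl]propan-1-one | COc1cc(O)ccc1CC[C@H](c1ccc(OCc2ccccc2)cc1)c1cc(CCC(=O)c2ccc(OCc3ccccc3)cc2)c(OCc2ccccc2)cc1OCc1ccccc1 | intermediate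
21 | 3-{2,4-dihydroxy-5-[(1R)-3-(4-hydroxy-2-methoxyphenyl)-1-(4-hydroxyphenyl)propyl]phenyl}-1-(4-hydroxyphenyl)propan-1-one | COc1cc(O)ccc1CC[C@H](c1ccc(O)cc1)c1cc(CCC(=O)c2ccc(O)cc2)c(O)cc1O | target

Total step count: 11
Longest linear sequence: 8 steps (steps 1, 2, 3, 4, 7, 8, 10, 11)

Steps most likely to fail

Step 7. The cycloaddition may be overtaken by conjugate addition of the diene without ring closure, by [2+2] addition at the ketene-acetal double bond, or by hydrolysis of the diene before it reacts. The fallback gives up ring construction and makes the same ketone by acyl substitution. It sets out from amide 5. Commercial 4-bromo-3-methoxyphenol is silylated (t-BuMe2SiCl, imidazole, DMF) to (4-bromo-3-methoxyphenoxy)(tert-butyl)dimethylsilane F1, and magnesium turnings in THF convert this into {4-[(tert-butyldimethylsilyl)oxy]-2-methoxyphenyl}magnesium bromide F2. Addition of F2 to 5 at 0 °C should give (3R)-3-[2,4-bis(benzyloxy)-5-bromophenyl]-3-[4-(benzyloxy)phenyl]-1-{4-[(tert-butyldimethylsilyl)oxy]-2-methoxyphenyl}propan-1-one F3 without touching the aryl bromide. n-Bu4NF in THF then frees the phenol, and the route is rejoined at 14.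

Step 3. Insertion into a β-aryl, ortho-substituted enamide may be slow, so that protodeboronation of the boronic acid wins, or the facial selectivity may be insufficient. The fallback replaces catalyst control by auxiliary control and sets out from aldehyde 2. Knoevenagel condensation with malonic acid in the Doebner modification (pyridine, piperidine, 90 °C) gives (2E)-3-[2,4-bis(benzyloxy)-5-bromophenyl]prop-2-enoic acid F4. Its pivaloyl mixed anhydride (t-BuCOCl, Et3N, THF) acylates (4S)-4-phenyl-1,3-oxazolidin-2-one in the presence of LiCl to give (4S)-3-[(2E)-3-[2,4-bis(benzyloxy)-5-bromophenyl]prop-2-enoyl]-4-phenyl-1,3-oxazolidin-2-one F5. Copper-mediated conjugate addition of 4-(benzyloxy)phenylmagnesium bromide (CuBr·SMe2, THF, −40 °C) to the chelated s-cis imide should occur on the face away from the 4-phenyl group. This gives (4S)-3-[(3R)-3-[2,4-bis(benzyloxy)-5-bromophenyl]-3-[4-(benzyloxy)phenyl]propanoyl]-4-phenyl-1,3-oxazolidin-2-one F6 as a diastereomer that can be purified by crystallisation. Me(MeO)NH·HCl with AlMe3 in CH2Cl2 exchanges the auxiliary for the N-methoxy-N-methylamide, and the route is rejoined at 5.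

Step 10. Oxidative addition to the electron-rich, ortho-alkoxy aryl bromide may be slow, β-hydride elimination may go toward the benzylic CH2 and leave an allylic alcohol, or palladium hydride may isomerise 18 before it couples. The fallback fixes the position of the carbonyl by an alkyne coupling and sets out from bromide 16. Ethynylmagnesium bromide is added to aldehyde 17 to give 1-[4-(benzyloxy)phenyl]prop-2-yn-1-ol F7. Copper-free Sonogashira coupling of F7 with 16 (PdCl2(MeCN)2, XPhos, Cs2CO3, MeCN, 80 °C) should give 4-{(3R)-3-[2,4-bis(benzyloxy)-5-{3-[4-(benzyloxy)phenyl]-3-hydroxyprop-1-yn-1-yl}phenyl]-3-[4-(benzyloxy)phenyl]propyl}-3-methoxyphenol F8. MnO2 in CH2Cl2 oxidises the propargylic alcohol to 3-{2,4-bis(benzyloxy)-5-[(1R)-1-[4-(benzyloxy)phenyl]-3-(4-hydroxy-2-methoxyphenyl)propyl]phenyl}-1-[4-(benzyloxy)phenyl]prop-2-yn-1-one F9. The hydrogenation conditions of step 11 then saturate the triple bond and remove the four benzyl groups, and the route is rejoined at 21.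

Further compounds
F1 | step 7 | (4-bromo-3-methoxyphenoxy)(tert-butyl)dimethylsilane | COc1cc(O[Si](C)(C)C(C)(C)C)ccc1Br
F2 | step 7 | {4-[(tert-butyldimethylsilyl)oxy]-2-methoxyphenyl}magnesium bromide | COc1cc(O[Si](C)(C)C(C)(C)C)ccc1[Mg]Br
F3 | step 7 | (3R)-3-[2,4-bis(benzyloxy)-5-bromophenyl]-3-[4-(benzyloxy)phenyl]-1-{4-[(tert-butyldimethylsilyl)oxy]-2-methoxyphenyl}propan-1-one | COc1cc(O[Si](C)(C)C(C)(C)C)ccc1C(=O)C[C@H](c1ccc(OCc2ccccc2)cc1)c1cc(Br)c(OCc2ccccc2)cc1OCc1ccccc1
F4 | step 3 | (2E)-3-[2,4-bis(benzyloxy)-5-bromophenyl]prop-2-enoic acid | OC(=O)/C=C/c1cc(Br)c(OCc2ccccc2)cc1OCc1ccccc1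
F5 | step 3 | (4S)-3-[(2E)-3-[2,4-bis(benzyloxy)-5-bromophenyl]prop-2-enoyl]-4-phenyl-1,3-oxazolidin-2-one | O=C(/C=C/c1cc(Br)c(OCc2ccccc2)cc1OCc1ccccc1)N1[C@@H](c2ccccc2)COC1=O
F6 | step 3 | (4S)-3-[(3R)-3-[2,4-bis(benzyloxy)-5-bromophenyl]-3-[4-(benzyloxy)phenyl]propanoyl]-4-phenyl-1,3-oxazolidin-2-one | O=C(C[C@H](c1ccc(OCc2ccccc2)cc1)c1cc(Br)c(OCc2ccccc2)cc1OCc1ccccc1)N1[C@@H](c2ccccc2)COC1=O
F7 | step 10 | 1-[4-(benzyloxy)phenyl]prop-2-yn-1-ol | C#CC(O)c1ccc(OCc2ccccc2)cc1
F8 | step 10 | 4-{(3R)-3-[2,4-bis(benzyloxy)-5-{3-[4-(benzyloxy)phenyl]-3-hydroxyprop-1-yn-1-yl}phenyl]-3-[4-(benzyloxy)phenyl]propyl}-3-methoxyphenol | COc1cc(O)ccc1CC[C@H](c1ccc(OCc2ccccc2)cc1)c1cc(C#CC(O)c2ccc(OCc3ccccc3)cc2)c(OCc2ccccc2)cc1OCc1ccccc1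
F9 | step 10 | 3-{2,4-bis(benzyloxy)-5-[(1R)-1-[4-(benzyloxy)phenyl]-3-(4-hydroxy-2-methoxyphenyl)propyl]phenyl}-1-[4-(benzyloxy)phenyl]prop-2-yn-1-one | COc1cc(O)ccc1CC[C@H](c1ccc(OCc2ccccc2)cc1)c1cc(C#CC(=O)c2ccc(OCc3ccccc3)cc2)c(OCc2ccccc2)cc1OCc1ccccc1
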